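The route rests on cutting the C2–C3 bond of the dihydrofuran ring. C2 carries the isopropenyl group and C3 the ester oxygen, cis to each other: a homoallylic alcohol pattern that an intramolecular carbonyl-ene reaction makes directly. In one operation the key step joins a formyl carbon to the CH carbon of an aryl enol ether, closes the five-membered oxygen ring, sets both stereocentres and reveals the isopropenyl group by hydrogen transfer from a methyl group. Its precursor is a benzaldehyde with a 2-methylprop-1-enyl ether ortho to the formyl group, an acetyl group para to that ether and an acetoxy group para to the formyl group. Acylation at O3 and release of the phenol finish the target.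

Key step: step 6

Assumption: the sense of induction of the scandium–pybox catalyst on this substrate cannot be assigned in advance, so the Ph-pybox enantiomer is taken to be the one that delivers the (2S,3S) series.

Step 1
Reactants: 1 1-(2,4-dimethoxyphenyl)ethan-1-one (2,4-dimethoxyacetophenone)
Product: 2 5-acetyl-2,4-dimethoxybenzaldehyde
Conditions: Cl2CHOMe, TiCl4, CH2Cl2, 0 °C to rt; then ice-cold aq. HCl
Reagents that add atoms: dichloromethyl methyl ether ClC(Cl)OC; water O
Why: Rieche formylation (electrophilic aromatic substitution) should enter at C5, the only position that is ortho to one methoxy group, para to the other, meta to the acetyl group and not wedged between the two ethers; a Vilsmeier reagent is avoided because it would attack the acetyl methyl group, and any methyl ether lost to TiCl4 is harmless since step 2 removes both.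

Step 2
Reactants: 2 5-acetyl-2,4-dimethoxybenzaldehyde
Product: 3 5-acetyl-2,4-dihydroxybenzaldehyde
Conditions: BCl3, CH2Cl2, −78 °C to rt; then H2O
Reagents that add atoms: none
Why: Chelation-assisted ether cleavage with BCl3 works here because each methoxy group sits ortho to a carbonyl group, so boron binds the carbonyl oxygen and chloride removes the neighbouring methyl group while aldehyde and ketone survive.

Step 3
Reactants: 3 5-acetyl-2,4-dihydroxybenzaldehyde; 4 3-chloro-2-methylprop-1-ene
Product: 5 5-acetyl-4-hydroxy-2-[(2-methylprop-2-en-1-yl)oxy]benzaldehyde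
Conditions: KHCO3, DMF, 50 °C
Reagents that add atoms: none
Why: Williamson etherification under weak-base control should select the hydroxyl beside the formyl group, which is the more acidic and less tightly hydrogen-bonded of the two (an aldehyde is a weaker hydrogen-bond acceptor than the ketone), while the ketone-chelated hydroxyl stays protonated.

Step 4
Reactants: 5 5-acetyl-4-hydroxy-2-[(2-methylprop-2-en-1-yl)oxy]benzaldehyde
Product: 6 2-acetyl-4-formyl-5-[(2-methylprop-2-en-1-yl)oxy]phenyl acetate
Conditions: Ac2O, pyridine, DMAP (cat.), CH2Cl2, 0 °C to rt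
Reagents that add atoms: acetic anhydride CC(=O)OC(C)=O
Why: DMAP-catalysed O-acetylation caps the remaining chelated phenol, which removes an o-hydroxyaryl ketone binding site for the Lewis acid of step 6 and makes the oxygen para to the formyl group a weaker donor.

Step 5
Reactants: 6 2-acetyl-4-formyl-5-[(2-methylprop-2-en-1-yl)oxy]phenyl acetate
Product: 7 2-acetyl-4-formyl-5-[(2-methylprop-1-en-1-yl)oxy]phenyl acetate
Conditions: RuHCl(CO)(PPh3)3 (5 mol %), toluene, 80 °C
Reagents that add atoms: none
Why: Ruthenium hydride-catalysed double-bond migration (hydrometalation, then β-hydride elimination) moves the 1,1-disubstituted alkene into conjugation with oxygen to give the more stable trisubstituted enol ether under neutral conditions that spare aldehyde, ketone and aryl acetate and lie well below the onset of a thermal ene or Claisen reaction.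

Step 6
Reactants: 7 2-acetyl-4-formyl-5-[(2-methylprop-1-en-1-yl)oxy]phenyl acetate
Product: 8 (2S,3S)-5-acetyl-3-hydroxy-2-(prop-1-en-2-yl)-2,3-dihydro-1-benzofuran-6-yl acetate
Conditions: Sc(OTf)3 (10 mol %), Ph-pybox (12 mol %, antipode giving the (2S,3S) product), 4 Å MS, CH2Cl2, −40 to −10 °C; Et3N quench
Reagents that add atoms: none
Why: Proposed new method: the scandium-bound formyl group of 7 is attacked in the arene plane by the enol ether CH carbon (C2–C3 bond) while the carbonyl oxygen takes a hydrogen from one of the geminal methyl groups through a six-membered, asynchronous ene transition state with positive charge building on the dimethyl-bearing carbon, so ring closure and formation of the isopropenyl group are a single event. The closest known reaction type is the catalytic asymmetric intramolecular carbonyl-ene cyclisation of olefinic aldehydes that carry a trisubstituted alkene (citronellal to isopulegol and its five-ring-forming relatives) under chiral Lewis acid catalysis, which has not been run with an aryl enol ether as the ene. The dihydrofuran ring closes 5-exo-trig onto the carbonyl carbon. C3 is set by the chiral ligand sphere, which selects the face of the aldehyde once it is twisted out of the arene plane, and C2 is set relative to C3 by the transition state, in which the ene ring and the nearly planar nascent five-membered ring share the forming bond and can only be cis-fused, so hydroxyl and isopropenyl end on the same face. The step needs bonding at the oxygen-bearing CH carbon and not at the dimethyl carbon, and a concerted course and not a stepwise Prins course; the first is secured because the aryloxy lone pair is drawn into a ring carrying a para acetyl and an ortho formyl group, so the alkene behaves as a plain trisubstituted olefin, and because the six-ring Prins adduct at the dimethyl carbon has no hydrogen to lose and can only revert. The acetate on O6 and the ketone at C5 keep the benzylic C3–O bond of 8 from ionising, which would otherwise erode the cis relation or lead to the benzofuran.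

Step 7
Reactants: 9 3-methylfuran-2(5H)-one
Product: 12 4-methoxybenzyl (Z)-4-acetoxy-2-methylbut-2-enoate, via potassium hydroxy carboxylate 10 (not isolated), via PMB hydroxy ester 11 (not isolated)
Conditions: KOH (0.98 equiv), MeOH/H2O, 0 °C; evaporate; 4-MeOC6H4CH2Cl, DMF, rt; then Ac2O, pyridine, DMAP (cat.), 0 °C to rt
Reagents that add atoms: potassium hydroxide [K+].[OH-]; 4-methoxybenzyl chloride COc1ccc(CCl)cc1; acetic anhydride CC(=O)OC(C)=O
Why: Lactone saponification, carboxylate O-alkylation and DMAP-catalysed acetylation in one pot keep the Z geometry inherited from the ring, and capping the carboxylate as its 4-methoxybenzyl ester before the hydroxyl is acetylated blocks the mixed-anhydride pathway by which the hydroxy acid would close back to the butenolide.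

Step 8
Reactants: 12 4-methoxybenzyl (Z)-4-acetoxy-2-methylbut-2-enoate
Product: 13 (Z)-4-acetoxy-2-methylbut-2-enoic acid
Conditions: TFA, anisole, CH2Cl2, 0 °C
Reagents that add atoms: none
Why: Acidolysis of the 4-methoxybenzyl ester (ionisation to the 4-methoxybenzyl cation, trapped by anisole) frees the acid without cleaving the primary acetate or isomerising the Z alkene.

Step 9
Reactants: 8 (2S,3S)-5-acetyl-3-hydroxy-2-(prop-1-en-2-yl)-2,3-dihydro-1-benzofuran-6-yl acetate; 13 (Z)-4-acetoxy-2-methylbut-2-enoic acid
Product: 15 (2S,3S)-6-acetoxy-5-acetyl-2-(prop-1-en-2-yl)-2,3-dihydro-1-benzofuran-3-yl (Z)-4-acetoxy-2-methylbut-2-enoate, via mixed anhydride 14 (not isolated)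
Conditions: 2,4,6-Cl3C6H2COCl, Et3N, toluene, 0 °C to rt; then 8, DMAP (0.5 equiv), toluene, rt
Reagents that add atoms: none
Why: Yamaguchi esterification should work because DMAP opens the mixed anhydride at the less hindered enoyl carbonyl and the acylpyridinium acylates the C3 hydroxyl without touching the C3–O bond, so both stereocentres are retained, and because the phenol is still acetylated no competing aryl ester can form.

Step 10
Reactants: 15 (2S,3S)-6-acetoxy-5-acetyl-2-(prop-1-en-2-yl)-2,3-dihydro-1-benzofuran-3-yl (Z)-4-acetoxy-2-methylbut-2-enoate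
Product: 16 (2S,3S)-5-acetyl-6-hydroxy-2-(prop-1-en-2-yl)-2,3-dihydro-1-benzofuran-3-yl (Z)-4-acetoxy-2-methylbut-2-enoate
Conditions: NH4OAc, MeOH/H2O (4:1), rt
Reagents that add atoms: none
Why: Chemoselective solvolysis of the aryl acetate, whose phenoxide is by far the better leaving group and which is further activated by the ortho acetyl group, should proceed under neutral ammonium acetate buffering that leaves the primary alkyl acetate and the hindered C3 enoate untouched and avoids a free phenoxide that could expel the C3 carboxylate.

Compound list
1 | 1-(2,4-dimethoxyphenyl)ethan-1-one | COc1ccc(C(C)=O)c(OC)c1 | starting material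
2 | 5-acetyl-2,4-dimethoxybenzaldehyde | COc1cc(OC)c(C(C)=O)cc1C=O | intermediate
3 | 5-acetyl-2,4-dihydroxybenzaldehyde | CC(=O)c1cc(C=O)c(O)cc1O | intermediate
4 | 3-chloro-2-methylprop-1-ene | C=C(C)CCl | starting material
5 | 5-acetyl-4-hydroxy-2-[(2-methylprop-2-en-1-yl)oxy]benzaldehyde | C=C(C)COc1cc(O)c(C(C)=O)cc1C=O | intermediate
6 | 2-acetyl-4-formyl-5-[(2-methylprop-2-en-1-yl)oxy]phenyl acetate | C=C(C)COc1cc(OC(C)=O)c(C(C)=O)cc1C=O | intermediate
7 | 2-acetyl-4-formyl-5-[(2-methylprop-1-en-1-yl)oxy]phenyl acetate | CC(C)=COc1cc(OC(C)=O)c(C(C)=O)cc1C=O | intermediate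
8 | (2S,3S)-5-acetyl-3-hydroxy-2-(prop-1-en-2-yl)-2,3-dihydro-1-benzofuran-6-yl acetate (2,3-cis) | C=C(C)[C@@H]1Oc2cc(OC(C)=O)c(C(C)=O)cc2[C@@H]1O | intermediate
9 | 3-methylfuran-2(5H)-one | CC1=CCOC1=O | starting material
10 | potassium (Z)-4-hydroxy-2-methylbut-2-enoate | [K+].[O-]C(=O)/C(C)=C\CO | intermediate
11 | 4-methoxybenzyl (Z)-4-hydroxy-2-methylbut-2-enoate | COc1ccc(COC(=O)/C(C)=C\CO)cc1 | intermediate
12 | 4-methoxybenzyl (Z)-4-acetoxy-2-methylbut-2-enoate | COc1ccc(COC(=O)/C(C)=C\COC(C)=O)cc1 | intermediate
13 | (Z)-4-acetoxy-2-methylbut-2-enoic acid | O=C(O)/C(C)=C\COC(C)=O | intermediate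
14 | (Z)-4-acetoxy-2-methylbut-2-enoic 2,4,6-trichlorobenzoic anhydride | O=C(OC(=O)/C(C)=C\COC(C)=O)c1c(Cl)cc(Cl)cc1Cl | intermediate
15 | (2S,3S)-6-acetoxy-5-acetyl-2-(prop-1-en-2-yl)-2,3-dihydro-1-benzofuran-3-yl (Z)-4-acetoxy-2-methylbut-2-enoate | C=C(C)[C@@H]1Oc2cc(OC(C)=O)c(C(C)=O)cc2[C@@H]1OC(=O)/C(C)=C\COC(C)=O | intermediate
16 | (2S,3S)-5-acetyl-6-hydroxy-2-(prop-1-en-2-yl)-2,3-dihydro-1-benzofuran-3-yl (Z)-4-acetoxy-2-methylbut-2-enoate | C=C(C)[C@@H]1Oc2cc(O)c(C(C)=O)cc2[C@@H]1OC(=O)/C(C)=C\COC(C)=O | target

Total step count: 10. Longest linear sequence: 8 steps (1 to 16 through steps 1–6, 9 and 10); the acid 13 is made in a 2-step side branch (steps 7 and 8).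

Steps most likely to fail

1. Step 6 (the new method). The cyclisation may fail through poor enantioface selection, through a stepwise Prins course that gives the trans isomer or dehydrates to the benzofuran, or through lack of turnover. The fallback uses known chemistry, sets out from 6 and returns at 8. Ozonolysis of the methallyl alkene of 6 (O3, CH2Cl2, −78 °C; Me2S) should give 2-acetyl-4-formyl-5-(2-oxopropoxy)phenyl acetate F1. A proline-catalysed intramolecular aldol reaction (5-enolexo, enamine at the aryloxy-flanked CH2, DMF, rt, proline antipode chosen for the 3S carbinol) should then close the same C2–C3 bond to the cis-configured (2R,3S)-2,5-diacetyl-3-hydroxy-2,3-dihydro-1-benzofuran-6-yl acetate F2, which is used at once because β-elimination to the benzofuran threatens. Non-basic Takai–Lombardo methylenation (Zn, CH2Br2, TiCl4, THF, 0 °C) of the more electrophilic α-aryloxy alkyl ketone, in preference to the hindered and donor-conjugated aryl ketone, should turn the 2-acetyl group into the isopropenyl group and deliver 8.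

2. Step 9. Acylation of the hindered cis alcohol may be slow, and the activated acid may isomerise from Z to E through DMAP adducts or vinylogous enolisation. The fallback sets out from 8 and returns at 15. Steglich acylation of 8 with 2-[bis(2,2,2-trifluoroethoxy)phosphoryl]propanoic acid (DCC, DMAP cat., CH2Cl2, 0 °C) should give (2S,3S)-6-acetoxy-5-acetyl-2-(prop-1-en-2-yl)-2,3-dihydro-1-benzofuran-3-yl 2-[bis(2,2,2-trifluoroethoxy)phosphoryl]propanoate F3. Still–Gennari olefination of this phosphonate with 2-oxoethyl acetate (KN(SiMe3)2, 18-crown-6, THF, −78 °C, base limiting so that only the phosphonate is deprotonated) then builds the Z-trisubstituted enoate on the substrate, so no preformed Z acid has to be activated.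

3. Step 3. Discrimination between the two chelated hydroxyls may be insufficient, giving the regioisomeric ether or bis-alkylation. The fallback sets out from 3 and returns at 5. The aldehyde is first masked as a cyclic acetal (2,2-dimethylpropane-1,3-diol, PPTS, benzene, Dean–Stark) to give 1-[5-(5,5-dimethyl-1,3-dioxan-2-yl)-2,4-dihydroxyphenyl]ethan-1-one F4, in which only the ketone-flanked hydroxyl is still chelated. Alkylation with 4 (K2CO3, acetone, reflux) then follows the established preference for the unchelated para hydroxyl of a 2,4-dihydroxyacetophenone and should give 1-{5-(5,5-dimethyl-1,3-dioxan-2-yl)-2-hydroxy-4-[(2-methylprop-2-en-1-yl)oxy]phenyl}ethan-1-one F5. Mild aqueous acid (1 M HCl, THF, rt) frees the aldehyde to give 5.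

Further compounds
F1 | step 6 | 2-acetyl-4-formyl-5-(2-oxopropoxy)phenyl acetate | CC(=O)COc1cc(OC(C)=O)c(C(C)=O)cc1C=O
F2 | step 6 | (2R,3S)-2,5-diacetyl-3-hydroxy-2,3-dihydro-1-benzofuran-6-yl acetate (2,3-cis) | CC(=O)[C@@H]1Oc2cc(OC(C)=O)c(C(C)=O)cc2[C@@H]1O
F3 | step 9 | (2S,3S)-6-acetoxy-5-acetyl-2-(prop-1-en-2-yl)-2,3-dihydro-1-benzofuran-3-yl 2-[bis(2,2,2-trifluoroethoxy)phosphoryl]propanoate | C=C(C)[C@@H]1Oc2cc(OC(C)=O)c(C(C)=O)cc2[C@@H]1OC(=O)C(C)P(=O)(OCC(F)(F)F)OCC(F)(F)F
F4 | step 3 | 1-[5-(5,5-dimethyl-1,3-dioxan-2-yl)-2,4-dihydroxyphenyl]ethan-1-one | CC(=O)c1cc(C2OCC(C)(C)CO2)c(O)cc1O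
F5 | step 3 | 1-{5-(5,5-dimethyl-1,3-dioxan-2-yl)-2-hydroxy-4-[(2-methylprop-2-en-1-yl)oxy]phenyl}ethan-1-one | C=C(C)COc1cc(O)c(C(C)=O)cc1C1OCC(C)(C)CO1
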